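The target places the C4' phenol oxygen on C7 and carbon C9 on the neighbouring C8, trans across the C7–C8 bond of the dihydrofuran ring (O, C7, C8, C3', C4'): the pattern left by anti addition of oxygen and carbon to an (E)-alkene. Both bonds, O–C7 and C8–C9, are therefore disconnected together. In one operation a chiral divalent palladium catalyst should make the ortho phenol add to the stilbene double bond and trap the C8–palladium bond with carbon monoxide and methanol, closing the ring and setting both stereocentres. The precursor is the (E)-2-hydroxystilbene from Heck coupling of 5-iodovanillin with 3,4,5-trimethoxystyrene; its formyl group later becomes the allylic alcohol side chain.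

Key step: step 3

Remark on the chemistry: the sense of induction of the bisoxazoline ligand in step 3 cannot be predicted with confidence, so it is assumed that the antipode leading to the (2R,3R) ester is identified in a pilot run (both antipodes are commercial).

Step 1
Reactants: 1 3,4,5-trimethoxybenzaldehyde; 2 methyltriphenylphosphonium bromide
Product: 3 3,4,5-trimethoxystyrene
Conditions: Ph3PCH3Br (1.3 equiv), KOtBu (1.25 equiv), THF, 0 °C to rt
Reagents that add atoms: methyltriphenylphosphonium bromide 2, C[P+](c1ccccc1)(c1ccccc1)c1ccccc1.[Br-] (supplies the CH2 carbon)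
Why: Wittig methylenation of a non-enolisable aromatic aldehyde with the ylide made in the flask is reliable and leaves the aryl methyl ethers untouched.

Step 2
Reactants: 3 3,4,5-trimethoxystyrene; 4 4-hydroxy-3-iodo-5-methoxybenzaldehyde (5-iodovanillin)
Product: 5 4-hydroxy-3-methoxy-5-[(E)-2-(3,4,5-trimethoxyphenyl)ethenyl]benzaldehyde
Conditions: Pd(OAc)2 (3 mol%), P(o-tol)3 (6 mol%), NaOAc (1.5 equiv), DMF, 100 °C
Reagents that add atoms: none
Why: In this Mizoroki–Heck reaction zerovalent palladium adds into the C–I bond of the formyl-activated aryl iodide, the styrene inserts at its terminal carbon and syn beta-hydride elimination should give the (E)-stilbene, the free ortho phenol and the aldehyde being tolerated by the mild carboxylate base.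

Step 3
Reactants: 5 4-hydroxy-3-methoxy-5-[(E)-2-(3,4,5-trimethoxyphenyl)ethenyl]benzaldehyde; 6 carbon monoxide; 7 methanol
Product: 8 methyl (2R,3R)-5-formyl-7-methoxy-2-(3,4,5-trimethoxyphenyl)-2,3-dihydro-1-benzofuran-3-carboxylate (trans)
Conditions: Pd(OCOCF3)2 (10 mol%), 2,2'-isopropylidenebis(4-phenyl-2-oxazoline) (12 mol%, using the enantiomer that gives the (2R,3R) ester), p-benzoquinone (1.5 equiv), CO (5 bar), MeOH (10 equiv), CH2Cl2, 0 °C to rt
Reagents that add atoms: carbon monoxide 6, [C-]#[O+]; methanol 7, CO
Why: Proposed new method: the cationic bisoxazoline complex of divalent palladium binds one enantioface of the C7=C8 bond, the ortho phenol oxygen attacks the benzylic carbon C7 from the opposite face (anti oxypalladation), and the benzylic C8–palladium bond so formed inserts carbon monoxide with retention before methanol cleaves the acylpalladium to the methyl ester, p-benzoquinone returning zerovalent palladium to the divalent state. The closest known reaction types are the palladium-catalysed intramolecular alkoxycarbonylation of hydroxyalkenes, the cyclisation–carbonylation of 2-alkynylphenols to benzofuran-3-carboxylates, the oxidative cyclisation of 2-hydroxystilbenes to 2-arylbenzofurans and enantioselective Wacker-type cyclisations of alkenylphenols with bisoxazoline-type ligands, none of which combines a 5-endo closure onto a stilbene with carbonylative capture. The dihydrofuran ring closes in the 5-endo-trig mode, the only one open to a hydroxyl ortho to the vinyl group, and the electron-rich trimethoxyphenyl ring directs the oxygen to C7 by stabilising positive charge there. C7 is set by the ligand through its choice of alkene face, and C8 is set relative to C7 by the substrate, since anti addition across the (E)-alkene followed by retentive insertion puts the ester trans to the aryl group. The selectivity most at stake is carbon monoxide insertion against beta-hydride loss of H7, which would aromatise the ring to a benzofuran; carbon monoxide pressure, a chelating ligand that leaves no vacant cis site and a low temperature favour insertion, and limiting methanol to a few equivalents keeps intermolecular methoxypalladation down. The formyl group para to the hydroxyl makes the phenol acidic enough to react without added base and protects this guaiacol-type ring from oxidation by the quinone.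

Step 4
Reactants: 8 methyl (2R,3R)-5-formyl-7-methoxy-2-(3,4,5-trimethoxyphenyl)-2,3-dihydro-1-benzofuran-3-carboxylate; 9 methyl (triphenylphosphoranylidene)acetate
Product: 10 methyl (2R,3R)-7-methoxy-5-[(E)-3-methoxy-3-oxoprop-1-en-1-yl]-2-(3,4,5-trimethoxyphenyl)-2,3-dihydro-1-benzofuran-3-carboxylate
Conditions: Ph3P=CHCO2Me (1.3 equiv), toluene, 80 °C
Reagents that add atoms: methyl (triphenylphosphoranylidene)acetate 9, COC(=O)C=P(c1ccccc1)(c1ccccc1)c1ccccc1
Why: Wittig olefination with a stabilised ylide is E-selective on aromatic aldehydes and needs no added base, so the C8–H (alpha to the ester, beta to the aryloxy group) should be neither epimerised nor eliminated.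

Step 5
Reactants: 10 methyl (2R,3R)-7-methoxy-5-[(E)-3-methoxy-3-oxoprop-1-en-1-yl]-2-(3,4,5-trimethoxyphenyl)-2,3-dihydro-1-benzofuran-3-carboxylate
Product: 11 (-)-(7R,8S,7'E)-3,4,5,5'-tetramethoxy-4',7-epoxy-8,3'-neolign-7'-ene-9,9'-diol (target)
Conditions: iBu2AlH (6 equiv), CH2Cl2, −78 to 0 °C; aq. potassium sodium tartrate
Reagents that add atoms: none
Why: Aluminium hydride reduction of esters with iBu2AlH should take the enoate 1,2-selectively to the allylic alcohol and the saturated ester to the primary alcohol, without touching the alkene, the aryl ethers or the two stereocentres.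

Compound list
1 | 3,4,5-trimethoxybenzaldehyde | COc1cc(C=O)cc(OC)c1OC | starting material
2 | methyltriphenylphosphonium bromide | C[P+](c1ccccc1)(c1ccccc1)c1ccccc1.[Br-] | starting material
3 | 3,4,5-trimethoxystyrene (5-ethenyl-1,2,3-trimethoxybenzene) | C=Cc1cc(OC)c(OC)c(OC)c1 | intermediate
4 | 4-hydroxy-3-iodo-5-methoxybenzaldehyde (5-iodovanillin) | COc1cc(C=O)cc(I)c1O | starting material
5 | 4-hydroxy-3-methoxy-5-[(E)-2-(3,4,5-trimethoxyphenyl)ethenyl]benzaldehyde | COc1cc(/C=C/c2cc(C=O)cc(OC)c2O)cc(OC)c1OC | intermediate
6 | carbon monoxide | [C-]#[O+] | starting material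
7 | methanol | CO | starting material
8 | methyl (2R,3R)-5-formyl-7-methoxy-2-(3,4,5-trimethoxyphenyl)-2,3-dihydro-1-benzofuran-3-carboxylate (2-aryl and 3-ester trans) | COc1cc([C@@H]2Oc3c(OC)cc(C=O)cc3[C@H]2C(=O)OC)cc(OC)c1OC | intermediate
9 | methyl (triphenylphosphoranylidene)acetate | COC(=O)C=P(c1ccccc1)(c1ccccc1)c1ccccc1 | starting material
10 | methyl (2R,3R)-7-methoxy-5-[(E)-3-methoxy-3-oxoprop-1-en-1-yl]-2-(3,4,5-trimethoxyphenyl)-2,3-dihydro-1-benzofuran-3-carboxylate (trans) | COc1cc([C@@H]2Oc3c(OC)cc(/C=C/C(=O)OC)cc3[C@H]2C(=O)OC)cc(OC)c1OC | intermediate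
11 | (-)-(7R,8S,7'E)-3,4,5,5'-tetramethoxy-4',7-epoxy-8,3'-neolign-7'-ene-9,9'-diol, i.e. (E)-3-[(2R,3S)-3-(hydroxymethyl)-7-methoxy-2-(3,4,5-trimethoxyphenyl)-2,3-dihydro-1-benzofuran-5-yl]prop-2-en-1-ol | COc1cc([C@@H]2Oc3c(OC)cc(/C=C/CO)cc3[C@H]2CO)cc(OC)c1OC | target

Total step count: 5. Longest linear sequence: 5 steps (1 to 3 to 5 to 8 to 10 to 11).

Steps most likely to fail

Step 3 (the proposed new method) is the riskiest. Three processes could defeat it:
- weak enantioface discrimination by the ligand;
- beta-hydride elimination outrunning carbon monoxide insertion, which aromatises the ring;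
- carbonylation at the phenol oxygen before it attacks the alkene, which leads to cyclocarbonylation to a six-membered lactone.

The fallback uses known chemistry, forms the C7–C8 bond instead, sets out from 4 and returns at 8. O-Alkylation of 4 with 3,4,5-trimethoxybenzyl bromide (K2CO3, DMF) should give 3-iodo-5-methoxy-4-[(3,4,5-trimethoxybenzyl)oxy]benzaldehyde F1. Palladium-catalysed coupling of the aryl iodide with methyl diazoacetate (Pd(PPh3)4, Ag2CO3, Et3N, toluene, rt) should give methyl 2-diazo-2-{5-formyl-3-methoxy-2-[(3,4,5-trimethoxybenzyl)oxy]phenyl}acetate F2. Enantioselective intramolecular C–H insertion of the rhodium carbenoid into the benzylic ether C–H bond, with dirhodium tetrakis[N-phthaloyl-(S)-tert-leucinate], Rh2(S-PTTL)4, or its antipode (dilute toluene, −60 °C), should give the cis ester methyl (2R,3S)-5-formyl-7-methoxy-2-(3,4,5-trimethoxyphenyl)-2,3-dihydro-1-benzofuran-3-carboxylate F3. Equilibration at C3 with catalytic NaOMe in MeOH at 0 °C should convert it to the more stable trans ester 8.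

Step 2 comes next. The free ortho-hydroxy aryl iodide may deactivate the catalyst as a phenoxide, and arylation at the internal alkene carbon would erode regioselectivity. The fallback fixes alkene geometry and regiochemistry before the coupling, sets out from 3 and returns at 5. Cross-metathesis of 3 with 4,4,5,5-tetramethyl-2-vinyl-1,3,2-dioxaborolane (second-generation Grubbs catalyst, CH2Cl2, 40 °C) should give 4,4,5,5-tetramethyl-2-[(E)-2-(3,4,5-trimethoxyphenyl)ethenyl]-1,3,2-dioxaborolane F4. Suzuki–Miyaura coupling of this boronate with 4 (Pd(PPh3)4, K2CO3, dioxane/H2O, 80 °C) should give 5.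

Step 5 is third. Two different esters must be reduced in one pot, so reduction at the hindered C8 ester may stall at the aldehyde stage, where enolisation can open the ring, or conjugate reduction of the enoate may compete. The fallback separates the two reductions, sets out from 8 and returns at 11. LiBH4 (THF, 0 °C to rt) should reduce aldehyde and ester of 8 to [(2R,3S)-3-(hydroxymethyl)-7-methoxy-2-(3,4,5-trimethoxyphenyl)-2,3-dihydro-1-benzofuran-5-yl]methanol F5. MnO2 (CH2Cl2, rt) should re-oxidise only the benzylic alcohol, giving (2R,3S)-3-(hydroxymethyl)-7-methoxy-2-(3,4,5-trimethoxyphenyl)-2,3-dihydro-1-benzofuran-5-carbaldehyde F6. Wittig reaction with (triphenylphosphoranylidene)acetaldehyde (toluene, 80 °C) should give (E)-3-[(2R,3S)-3-(hydroxymethyl)-7-methoxy-2-(3,4,5-trimethoxyphenyl)-2,3-dihydro-1-benzofuran-5-yl]prop-2-enal F7. Luche reduction (NaBH4, CeCl3·7H2O, MeOH, 0 °C) should then give 11.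

Further compounds
F1 | step 3 | 3-iodo-5-methoxy-4-[(3,4,5-trimethoxybenzyl)oxy]benzaldehyde | COc1cc(C=O)cc(I)c1OCc1cc(OC)c(OC)c(OC)c1
F2 | step 3 | methyl 2-diazo-2-{5-formyl-3-methoxy-2-[(3,4,5-trimethoxybenzyl)oxy]phenyl}acetate | COC(=O)C(=[N+]=[N-])c1cc(C=O)cc(OC)c1OCc1cc(OC)c(OC)c(OC)c1
F3 | step 3 | methyl (2R,3S)-5-formyl-7-methoxy-2-(3,4,5-trimethoxyphenyl)-2,3-dihydro-1-benzofuran-3-carboxylate (cis) | COc1cc([C@@H]2Oc3c(OC)cc(C=O)cc3[C@@H]2C(=O)OC)cc(OC)c1OC
F4 | step 2 | 4,4,5,5-tetramethyl-2-[(E)-2-(3,4,5-trimethoxyphenyl)ethenyl]-1,3,2-dioxaborolane | COc1cc(/C=C/B2OC(C)(C)C(C)(C)O2)cc(OC)c1OC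
F5 | step 5 | [(2R,3S)-3-(hydroxymethyl)-7-methoxy-2-(3,4,5-trimethoxyphenyl)-2,3-dihydro-1-benzofuran-5-yl]methanol | COc1cc([C@@H]2Oc3c(OC)cc(CO)cc3[C@H]2CO)cc(OC)c1OC
F6 | step 5 | (2R,3S)-3-(hydroxymethyl)-7-methoxy-2-(3,4,5-trimethoxyphenyl)-2,3-dihydro-1-benzofuran-5-carbaldehyde | COc1cc([C@@H]2Oc3c(OC)cc(C=O)cc3[C@H]2CO)cc(OC)c1OC
F7 | step 5 | (E)-3-[(2R,3S)-3-(hydroxymethyl)-7-methoxy-2-(3,4,5-trimethoxyphenyl)-2,3-dihydro-1-benzofuran-5-yl]prop-2-enal | COc1cc([C@@H]2Oc3c(OC)cc(/C=C/C=O)cc3[C@H]2CO)cc(OC)c1OC
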